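(Readings and results are simulated for an exercise; scatter was added.)

In a one-step world starting material becomes target and stays target, so the share of target in what has formed never moves. These flasks have a second step, because target tops out and then sinks, so you count how many turnovers of that second step each flask has been given.

| flask | starting material | protic impurity | remark | time |
|---|---|---|---|---|
| alder | 0.044 M | 5 mM | run made earlier |  |
| elm | 0.080 M | 5 mM | run made earlier |  |
| north | 0.050 M | 5.00 mM |  | 80 min |
| north-west | 0.030 M | 5.00 mM |  | 120 min |

| run | time / min | target / % | isomer of the product / % |
|---|---|---|---|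
| alder | 6.00 | 23.8 | 2.6 |
| alder | 12.0 | 34.9 | 4.5 |
| alder | 20.0 | 42.8 | 9.3 |
| alder | 25.0 | 46.8 | 12.1 |
| alder | 30.0 | 47.9 | 15.7 |
| alder | 40.0 | 47.4 | 17.9 |
| elm | 2.50 | 12.8 | 1.5 |
| elm | 8.00 | 28.9 | 2.9 |
| elm | 15.0 | 40.7 | 6.0 |
| elm | 20.0 | 46.6 | 9.1 |
| elm | 30.0 | 49.0 | 14.5 |
| elm | 40.0 | 46.7 | 19.5 |

(standard deviation of a reading: 1 percentage point)

1. the flask that ends with the higher share of target in all that became target or isomer of the product or over-reaction product, or "neither" when 2 percentage points or less lies between them (north / north-west / neither)
2. share of target in all that became target or isomer of the product or over-reaction product, north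
3. share of target in all that became target or isomer of the product or over-reaction product, north-west

- in a conversion other conformer counts as not yet reacted

Alder and elm, at 0.044 M and 0.080 M, read 47.4% and 46.7% of target at 40.0 min. You therefore treat each step as pseudo-first-order at this impurity, and the clock is what separates north from north-west. The first alder reading gives the making constant:

k_make = −ln(1 − target − isomer)/t = 0.0511 min⁻¹

Way one uses the top of the curve, read at about 35.0 min and 47.6%. There, making equals loss, k_make·c(starting material) = k_loss·c(target):

k_loss = k_make·exp(−k_make·t)/target = 0.0179 min⁻¹

This is the loss constant of target, its exits taken together. Way two divides the rise of isomer by the target present: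

k_isomer = 0.00902 min⁻¹

They part, way one being faster. Which one cheats? Way two watches isomer, whereas the question also counts over-reaction product, of which no reading exists. Way one asks nothing about where target goes, so you keep way one.

With n = k_loss·t, and starting material reckoned down to 1.68% in north, the share is:

share = k_make/(k_make − k_loss)·exp(−n)

north: n = 1.43, share 36.7%
north-west: n = 2.15, share 17.9%

North leads by 19 percentage points, against a margin of 2 points.

The forecast names north, with 35% and 20%, saying “North, stopped earlier, keeps the higher share.”, and it stands below my north and above my north-west.

The flask gives north, with 34.5% in north and 20.3% in north-west.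

    target ⇌ isomer of the product (K = 4.10, k = 1.90 × 10⁻⁴ s⁻¹)
    starting material + protic impurity → quenched substrate (k = 0.240 M⁻¹ s⁻¹)
    2 other conformer → self-condensation product (k = 0.0830 M⁻¹ s⁻¹)
    other conformer → isomer of the product (k = 3.40 × 10⁻⁴ s⁻¹)
    starting material ⇌ other conformer (K = 0.120, k = 0.00190 s⁻¹)
    target → over-reaction product (k = 1.20 × 10⁻⁴ s⁻¹)
    starting material → target (k = 9.30 × 10⁻⁴ s⁻¹)

My count stood 2.2 points above north and 2.4 points below north-west. At 80 min in north, target is made more slowly than it is used up, at 0.140 of that rate. Read north at 3.0 h and the count gives n = 3.23 and a share of 6.11%, while that flask holds 11.6%.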